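Left-handed product stalls with substrate left: in Thursday's run it goes from 14.7% to 15.0% between 10.0 min and 12.0 min, a step of 0.3 percentage points against a scatter of 0.5 points, while 42.7% left-handed and 42.5% right-handed substrate remain.

| flask | left-handed substrate | right-handed substrate | coupling partner | precatalyst | remark | time |
|---|---|---|---|---|---|---|
| Thursday's | 0.050 M | 0.050 M | 4 equiv | 0.025 mol% | run made earlier |  |
| Friday's | 0.050 M | 0.050 M | 4 equiv | 0.1 mol% | run made earlier |  |
| Tuesday's | 0.10 M | 0.10 M | 4 equiv | 0.05 mol% | run made earlier |  |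
| flask | 0.050 M | 0.050 M | 4.00 equiv | 0.05 mol% |  | 15 min |

| run | time / min | left-handed substrate / % | right-handed substrate / % | left-handed product / % |
|---|---|---|---|---|
| Thursday's | 0.667 | 46.0 | 48.3 | 3.8 |
| Thursday's | 2.00 | 45.0 | 44.7 | 8.4 |
| Thursday's | 3.00 | 44.6 | 44.4 | 10.5 |
| Thursday's | 5.00 | 43.8 | 44.4 | 12.1 |
| Thursday's | 8.00 | 42.4 | 42.7 | 13.4 |
| Thursday's | 10.0 | 42.4 | 42.1 | 14.7 |
| Thursday's | 12.0 | 42.7 | 42.5 | 15.0 |
| Friday's | 0.667 | 40.9 | 44.6 | 13.5 |
| Friday's | 2.00 | 36.5 | 36.2 | 27.1 |
| Friday's | 3.00 | 32.7 | 34.2 | 32.3 |
| Friday's | 5.00 | 31.2 | 32.4 | 35.8 |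
| Friday's | 8.00 | 30.7 | 30.1 | 38.5 |
| Friday's | 10.0 | 30.4 | 29.6 | 39.3 |
| Friday's | 12.0 | 29.3 | 30.2 | 41.0 |
| Tuesday's | 2.50 | 32.6 | 33.4 | 33.3 |
| Tuesday's | 5.00 | 31.6 | 30.9 | 36.5 |
| Tuesday's | 8.00 | 30.9 | 30.5 | 37.5 |
| Tuesday's | 10.0 | 29.1 | 30.8 | 38.6 |
| Tuesday's | 12.0 | 30.4 | 31.2 | 38.0 |

(standard deviation of a reading: 0.5 percentage points)

- part of the left-handed substrate and right-handed substrate charged together that has reacted at 15 min
- excess of left-handed product over right-handed product in the product at 15 min
- excess of right-handed substrate over left-handed substrate among what is left of the two at 15 min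

Take the stall index Λ, the natural logarithm of substrate charged over substrate left, read from left-handed product at the last reading: 0.163 on Thursday, 0.528 on Friday, 0.478 on Tuesday.

Which input must you know well? Time matters little in Thursday's run, as that small step shows. At fixed precatalyst molarity, concentration shifts Λ little: Tuesday's run has twice Friday's substrates and coupling partner and half its loading, and its Λ reads 0.0500 lower. At fixed concentration, loading matters: a factor 4.00 from Thursday to Friday raises Λ by a factor 3.24.

The flask has twice Thursday's loading and half Friday's, at their concentration. As a first round, doubling Thursday's Λ gives 0.325 and halving Friday's gives 0.264, so the Λ read in these two runs is not proportional to loading. Put that disagreement back in: n = 0.849, the stall order, is how steeply Λ rises with loading at fixed concentration. Then Λ = 0.293, and your c is 25.4%. Friday's substrates read level at 29.3% and 30.2%, and its balance closes at 100%, so expect eS near zero and eP high.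

The forecast says c 26%, eP 100%, eS 0%, holding that “the plateau conversion is nearly independent of concentration”.

The flask gives c 27.4%, eP 96.1%, eS 0.0321%.

    precatalyst ⇌ free catalyst (K = 0.140, k = 0.00790 s⁻¹)
    coupling partner + free catalyst + left-handed substrate → free catalyst + left-handed product (k = 21000 L² mol⁻² s⁻¹)
    coupling partner + free catalyst + right-handed substrate → free catalyst + right-handed product (k = 410 L² mol⁻² s⁻¹)
    2 coupling partner → homo dimer (k = 0.110 L mol⁻¹ s⁻¹)
    free catalyst → spent catalyst (k = 0.00420 s⁻¹)
    left-handed substrate ⇌ right-handed substrate (k = 0.0590 s⁻¹)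

That c means Λ = 0.320 in this flask. Here coupling partner is the limiting reagent: 0.96% of its charge remains at 15 min, far less than the 73% of left-handed substrate. By then the homo dimer holds 0.171 M of coupling partner, more than the 0.0274 M held in the two products. For the neighbour with 0.085 mol% precatalyst, n gives Λ = 0.460, so c is 36.8%; computed, it is 38.2%.

(The readings were generated by integration from invented constants; the scatter is artificial.)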